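**Plan**

1. Retrosynthetic cuts: (i) the C7 carbinol of the octahydroazulene back to its enone; (ii) the cyclopentane bond C1–C8a (tertiary carbinol carbon to ring-fusion carbon) by reductive ketyl–enone cyclisation; (iii) the bond from C5 of the seven-membered ring to the ethylene bridge by addition of a left-half alkyl-metal to a vinylogous ester with Stork–Danheiser transposition.
2. Enabling feature: the carbinol carbon C1 (Me, OH) is 1,4-related to the carbinol carbon C7 through C8a–C8. C8a is therefore the β-carbon of a C7 enone inside the seven-membered ring and lies five atoms from the ketone carbon of a 3-oxobutyl chain on C3a, so a ketyl closes the five-membered ring 5-exo onto a pre-formed cross-conjugated cycloheptadienone.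
3. Left half (steps 1–9): geranyl bromide → ketophosphonate → enone → double Shi epoxidation → regiodefined enol silane → epoxide-opening cascade forming oxepane and cyclohexanone together → methyl addition → iodide.
4. Right half (steps 10–15): cycloheptane-1,3-dione → vinylogous ester → dienone → Cu-catalysed asymmetric conjugate addition with enolate methylation (three components) → gem-dimethyl → 4,5-dehydrogenation.
5. Union and end game (steps 16–19): organocerium addition and acid transposition join the halves and unmask dienone, methyl ketone and both alcohols; SmI2 closes the cyclopentanol; acetylation; CBS reduction.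
6. Stereochemistry: benzoxepine C3, C5a, C9a from the Shi epoxides, with C6 and C7 following from the chair transition state and equatorial methyl delivery; azulene C3a from the chiral Cu catalyst; C8a and C1 from the ring closure; C7 from the CBS catalyst.

Key step: step 17

Remark (assumption): the D-fructose-derived Shi ketone is taken to give the (R)-configured epoxides of E-trisubstituted alkenes, and the ferrocenyl diphosphine antipode in step 13 is the one that gives the 6S adduct.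

Step 1
Reactants: 1 geranyl bromide; 2 dimethyl (2-oxopropyl)phosphonate
Product: 3 dimethyl [(5E)-6,10-dimethyl-2-oxoundeca-5,9-dien-1-yl]phosphonate
Conditions: 2, NaH, THF, 0 °C; n-BuLi, 0 °C; then 1, 0 °C → rt
Reagents that add atoms: none
Why: The dianion of the β-ketophosphonate should be alkylated at its more basic terminal (γ) carbon by the primary allylic bromide in an SN2 reaction (dianion γ-alkylation), leaving the E-alkene untouched.

Step 2
Reactants: 3 dimethyl [(5E)-6,10-dimethyl-2-oxoundeca-5,9-dien-1-yl]phosphonate; 4 (benzyloxy)acetaldehyde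
Product: 5 (2E,7E)-1-(benzyloxy)-8,12-dimethyltrideca-2,7,11-trien-4-one
Conditions: LiCl, i-Pr2NEt, MeCN, rt
Reagents that add atoms: none
Why: Horner–Wadsworth–Emmons olefination under Masamune–Roush conditions should give the E-enone, which carries the two-carbon handle for the later fragment union.

Step 3
Reactants: 5 (2E,7E)-1-(benzyloxy)-8,12-dimethyltrideca-2,7,11-trien-4-one
Product: 6 (2E)-1-(benzyloxy)-6-[(2R,3R)-3-{2-[(2R)-3,3-dimethyloxiran-2-yl]ethyl}-3-methyloxiran-2-yl]hex-2-en-4-one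
Conditions: D-fructose-derived Shi ketone (0.4 equiv), Oxone, K2CO3, n-Bu4NHSO4 (cat.), MeCN/dimethoxymethane–aq. borate buffer, 0 °C
Reagents that add atoms: potassium peroxymonosulfate (Oxone), [K+].[O-]S(=O)(=O)OO
Why: Shi asymmetric epoxidation, in which the chiral dioxirane epoxidises the two electron-rich trisubstituted alkenes through a spiro transition state (reagent control) to the (R)-configured epoxides while the electron-poor enone alkene reacts much more slowly.

Step 4
Reactants: 6 (2E)-1-(benzyloxy)-6-[(2R,3R)-3-{2-[(2R)-3,3-dimethyloxiran-2-yl]ethyl}-3-methyloxiran-2-yl]hex-2-en-4-one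
Product: 7 triethyl{[(3Z)-6-(benzyloxy)-1-[(2R,3R)-3-{2-[(2R)-3,3-dimethyloxiran-2-yl]ethyl}-3-methyloxiran-2-yl]hex-3-en-3-yl]oxy}silane
Conditions: RhCl(PPh3)3 (2 mol%), Et3SiH, THF, 50 °C
Reagents that add atoms: triethylsilane, CC[SiH](CC)CC
Why: Rh-catalysed 1,4-hydrosilylation of the enone should deliver the silyl enol ether regiospecifically on the former enone side (Z geometry from the s-cis conformer), which base could not do with this dialkyl ketone, and the epoxides are inert to the neutral conditions.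

Step 5
Reactants: 7 triethyl{[(3Z)-6-(benzyloxy)-1-[(2R,3R)-3-{2-[(2R)-3,3-dimethyloxiran-2-yl]ethyl}-3-methyloxiran-2-yl]hex-3-en-3-yl]oxy}silane
Product: 8 (3R,5aR,6R,9aR)-6-[2-(benzyloxy)ethyl]-2,2,5a-trimethyl-3-[(triethylsilyl)oxy]octahydro-1-benzoxepin-7(2H)-one
Conditions: TESOTf (0.3 equiv), 2,6-di-tert-butyl-4-methylpyridine, CH2Cl2, −78 °C; aq. NaHCO3; then DBU (cat.), CH2Cl2, rt
Reagents that add atoms: none
Why: Silyl-triflate-promoted epoxide-opening cascade (tandem oxa- and carbacyclisation terminated by an enol silane) in which the silylated terminal epoxide is opened at its tertiary carbon by the neighbouring epoxide oxygen and the resulting epoxonium ion is opened at its tertiary carbon with inversion by the Z-enol silane in a chair transition state, so that the trans ring fusion (5aR,9aR) and C3 come from the epoxides, the C6 side chain is equatorial (DBU converges any epimer), and the silyl group ends on the C3 oxygen.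

Step 6
Reactants: 8 (3R,5aR,6R,9aR)-6-[2-(benzyloxy)ethyl]-2,2,5a-trimethyl-3-[(triethylsilyl)oxy]octahydro-1-benzoxepin-7(2H)-one
Product: 9 (3R,5aR,6R,7S,9aR)-6-[2-(benzyloxy)ethyl]-2,2,5a,7-tetramethyl-3-[(triethylsilyl)oxy]decahydro-1-benzoxepin-7-ol
Conditions: CeCl3 (anhydrous), MeLi, THF, −78 °C
Reagents that add atoms: methyllithium, [Li]C
Why: Organocerium 1,2-addition to an enolisable ketone, in which the methyl group should enter from the equatorial direction because the axial path is blocked by the syn-axial angular methyl at C5a, giving the axial 7-OH and equatorial 7-Me (7S).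

Step 7
Reactants: 9 (3R,5aR,6R,7S,9aR)-6-[2-(benzyloxy)ethyl]-2,2,5a,7-tetramethyl-3-[(triethylsilyl)oxy]decahydro-1-benzoxepin-7-ol
Product: 10 {[(3R,5aR,6R,7S,9aR)-6-[2-(benzyloxy)ethyl]-2,2,5a,7-tetramethyl-7-[(trimethylsilyl)oxy]decahydro-1-benzoxepin-3-yl]oxy}triethylsilane
Conditions: TMSOTf, 2,6-lutidine, CH2Cl2, −78 → 0 °C
Reagents that add atoms: trimethylsilyl trifluoromethanesulfonate, C[Si](C)(C)OS(=O)(=O)C(F)(F)F
Why: Silyl ether protection of the hindered tertiary alcohol with a silyl triflate prevents tetrahydrofuran formation and alkoxide interference in the iodide and organolithium steps.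

Step 8
Reactants: 10 {[(3R,5aR,6R,7S,9aR)-6-[2-(benzyloxy)ethyl]-2,2,5a,7-tetramethyl-7-[(trimethylsilyl)oxy]decahydro-1-benzoxepin-3-yl]oxy}triethylsilane
Product: 11 2-[(3R,5aR,6R,7S,9aR)-2,2,5a,7-tetramethyl-3-[(triethylsilyl)oxy]-7-[(trimethylsilyl)oxy]decahydro-1-benzoxepin-6-yl]ethan-1-ol
Conditions: H2 (1 atm), Pd(OH)2/C, EtOAc, rt
Reagents that add atoms: none
Why: Hydrogenolysis of the benzyl ether in a neutral aprotic solvent should free the primary alcohol, since the molecule has no alkene and the silyl ethers are stable under these conditions.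

Step 9
Reactants: 11 2-[(3R,5aR,6R,7S,9aR)-2,2,5a,7-tetramethyl-3-[(triethylsilyl)oxy]-7-[(trimethylsilyl)oxy]decahydro-1-benzoxepin-6-yl]ethan-1-ol
Product: 12 triethyl{[(3R,5aR,6R,7S,9aR)-6-(2-iodoethyl)-2,2,5a,7-tetramethyl-7-[(trimethylsilyl)oxy]decahydro-1-benzoxepin-3-yl]oxy}silane
Conditions: I2, PPh3, imidazole, CH2Cl2, 0 °C
Reagents that add atoms: iodine, II
Why: Appel-type iodination converts the primary alcohol into the iodide by SN2 displacement of the oxyphosphonium group without touching a stereocentre.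

Step 10
Reactants: 13 cycloheptane-1,3-dione
Product: 14 2-methylcycloheptane-1,3-dione
Conditions: MeI, K2CO3, acetone, reflux
Reagents that add atoms: iodomethane, CI
Why: C-Alkylation of the 1,3-dione enolate at the doubly activated C2 (1,3-dicarbonyl alkylation) gives a symmetric product with no fixed stereocentre.

Step 11
Reactants: 14 2-methylcycloheptane-1,3-dione
Product: 15 2-methyl-3-(2-methylpropoxy)cyclohept-2-en-1-one
Conditions: i-BuOH, p-TsOH (cat.), toluene, reflux (Dean–Stark)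
Reagents that add atoms: 2-methylpropan-1-ol, CC(C)CO
Why: Acid-catalysed enol etherification with azeotropic removal of water (vinylogous ester formation) can give only one regioisomer because the dione is symmetric.

Step 12
Reactants: 15 2-methyl-3-(2-methylpropoxy)cyclohept-2-en-1-one
Product: 17 2-methyl-3-(2-methylpropoxy)cyclohepta-2,6-dien-1-one, via selenide 16 (not isolated)
Conditions: LDA, THF, −78 °C; PhSeCl; then 30% H2O2, pyridine, CH2Cl2, 0 °C → rt
Reagents that add atoms: none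
Why: Kinetic deprotonation of a vinylogous ester occurs at the α′ carbon (C7), and α-selenenylation followed by selenoxide syn-elimination should then give the cross-conjugated dienone.

Step 13
Reactants: 17 2-methyl-3-(2-methylpropoxy)cyclohepta-2,6-dien-1-one; 18 2-(2-bromoethyl)-2-methyl-1,3-dioxolane
Product: 20 (6S,7S)-2,7-dimethyl-6-[2-(2-methyl-1,3-dioxolan-2-yl)ethyl]-3-(2-methylpropoxy)cyclohept-2-en-1-one, via Grignard reagent 19 (not isolated)
Conditions: 18, Mg, THF, rt; CuBr·SMe2 (5 mol%), Josiphos-type ferrocenyl diphosphine (6 mol%), t-BuOMe, −75 °C; then MeI, DMPU, −75 °C → rt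
Reagents that add atoms: iodomethane, CI
Why: Copper-catalysed asymmetric conjugate addition of the Grignard reagent to the unsubstituted enone arm (the alkoxy-bearing arm is a deactivated vinylogous ester) sets C6 by ligand control, and the magnesium enolate is methylated anti to the new side chain in a three-component conjugate addition–alkylation.

Step 14
Reactants: 20 (6S,7S)-2,7-dimethyl-6-[2-(2-methyl-1,3-dioxolan-2-yl)ethyl]-3-(2-methylpropoxy)cyclohept-2-en-1-one
Product: 21 (6S)-2,7,7-trimethyl-6-[2-(2-methyl-1,3-dioxolan-2-yl)ethyl]-3-(2-methylpropoxy)cyclohept-2-en-1-one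
Conditions: LDA, THF, −78 °C; MeI, DMPU, −78 → 0 °C
Reagents that add atoms: iodomethane, CI
Why: Kinetic α′-enolate formation at the C7 methine and methylation (enolate alkylation) installs the gem-dimethyl group and removes the C7 stereocentre while leaving C6 untouched.

Step 15
Reactants: 21 (6S)-2,7,7-trimethyl-6-[2-(2-methyl-1,3-dioxolan-2-yl)ethyl]-3-(2-methylpropoxy)cyclohept-2-en-1-one
Product: 23 (6R)-2,7,7-trimethyl-6-[2-(2-methyl-1,3-dioxolan-2-yl)ethyl]-3-(2-methylpropoxy)cyclohepta-2,4-dien-1-one, via silyl dienol ether 22 (not isolated)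
Conditions: LDA, THF, −78 °C; TMSCl, −78 → 0 °C; solvent exchange; Pd(OAc)2 (1.1 equiv), MeCN, rt
Reagents that add atoms: none
Why: With no α′-hydrogen left, LDA removes a γ-hydrogen (C4) to give the extended dienolate, which is trapped on oxygen, and Saegusa–Ito oxidation of this silyl dienol ether (Pd at C4, β-hydride elimination from C5) should give the linear 2,4-dienone without involving C6 (the descriptor changes only because of CIP priorities).

Step 16
Reactants: 12 triethyl{[(3R,5aR,6R,7S,9aR)-6-(2-iodoethyl)-2,2,5a,7-tetramethyl-7-[(trimethylsilyl)oxy]decahydro-1-benzoxepin-3-yl]oxy}silane; 23 (6R)-2,7,7-trimethyl-6-[2-(2-methyl-1,3-dioxolan-2-yl)ethyl]-3-(2-methylpropoxy)cyclohepta-2,4-dien-1-one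
Product: 27 (5R)-3-{2-[(3R,5aR,6R,7S,9aR)-3,7-dihydroxy-2,2,5a,7-tetramethyldecahydro-1-benzoxepin-6-yl]ethyl}-2,4,4-trimethyl-5-(3-oxobutyl)cyclohepta-2,6-dien-1-one, via alkyllithium 24 (not isolated), via alkylcerium dichloride 25 (not isolated), via carbinol adduct 26 (not isolated)
Conditions: 12, t-BuLi (2.1 equiv), Et2O/pentane, −78 °C; CeCl3, THF, −78 °C; 23, −78 → 0 °C; then 1 M HCl, THF, rt
Reagents that add atoms: water, O
Why: Iodine–lithium exchange and transmetalation give a weakly basic organocerium that should add 1,2 to the hindered vinylogous-ester carbonyl, and aqueous acid then ionises the tertiary allylic carbinol and hydrolyses the enol ether (Stork–Danheiser transposition) to the cross-conjugated dienone while also cleaving the dioxolane and both silyl ethers, with no new stereocentre formed.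

Step 17
Reactants: 27 (5R)-3-{2-[(3R,5aR,6R,7S,9aR)-3,7-dihydroxy-2,2,5a,7-tetramethyldecahydro-1-benzoxepin-6-yl]ethyl}-2,4,4-trimethyl-5-(3-oxobutyl)cyclohepta-2,6-dien-1-one
Product: 28 (1R,3aR,8aR)-5-{2-[(3R,5aR,6R,7S,9aR)-3,7-dihydroxy-2,2,5a,7-tetramethyldecahydro-1-benzoxepin-6-yl]ethyl}-1-hydroxy-1,4,4,6-tetramethyl-2,3,3a,4,8,8a-hexahydroazulen-7(1H)-one
Conditions: SmI2 (2.5 equiv), HMPA, t-BuOH, THF, −78 °C; aq. NH4Cl
Reagents that add atoms: none
Why: SmI2–HMPA transfers one electron to the 3-oxobutyl ketone (or reversibly to the dienone) to give a Sm(III)-bound ketyl that adds to C6 of the cyclohepta-2,6-dienone (the future C8a), and the resulting α-keto radical is reduced to a samarium dienolate that is protonated at C7 (future C8) to regenerate the tetrasubstituted enone. The closest known reaction type is the SmI2-mediated ketyl–olefin (ketone–enone) reductive cyclisation. The only ring closed is the cyclopentane, by 5-exo-trig attack in a chair-like transition state. C8a is controlled by the existing C5 stereocentre, because the three-atom tether can reach only the enone face on which it stands, which forces the cis ring fusion. C1 is controlled by the preference of the bulky, electron-rich O–Sm(III)(HMPA)n group to point away from the enone α-carbon, which should place the hydroxyl cis to H-8a and the methyl cis to C8 as in the target. The step needs C–C bond formation to outrun simple dienone reduction and needs attack at C6 and not at the other β-carbon; the substrate secures this because C6 is an unhindered CH five atoms from the ketone carbon, whereas C3 is tetrasubstituted, flanked by the quaternary C4 and reachable only by a slower 6-exo closure.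

Step 18
Reactants: 28 (1R,3aR,8aR)-5-{2-[(3R,5aR,6R,7S,9aR)-3,7-dihydroxy-2,2,5a,7-tetramethyldecahydro-1-benzoxepin-6-yl]ethyl}-1-hydroxy-1,4,4,6-tetramethyl-2,3,3a,4,8,8a-hexahydroazulen-7(1H)-one
Product: 29 (3R,5aR,6R,7S,9aR)-7-hydroxy-6-{2-[(1R,3aR,8aR)-1-hydroxy-1,4,4,6-tetramethyl-7-oxo-1,2,3,3a,4,7,8,8a-octahydroazulen-5-yl]ethyl}-2,2,5a,7-tetramethyldecahydro-1-benzoxepin-3-yl acetate
Conditions: Ac2O, pyridine, DMAP (cat.), CH2Cl2, 0 °C → rt
Reagents that add atoms: acetic anhydride, CC(=O)OC(C)=O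
Why: DMAP-catalysed esterification should acylate the only secondary alcohol, because the two tertiary alcohols are too hindered to react under these conditions.

Step 19
Reactants: 29 (3R,5aR,6R,7S,9aR)-7-hydroxy-6-{2-[(1R,3aR,8aR)-1-hydroxy-1,4,4,6-tetramethyl-7-oxo-1,2,3,3a,4,7,8,8a-octahydroazulen-5-yl]ethyl}-2,2,5a,7-tetramethyldecahydro-1-benzoxepin-3-yl acetate
Product: 30 (3R,5aR,6R,7S,9aR)-6-{2-[(1R,3aR,7R,8aR)-1,7-dihydroxy-1,4,4,6-tetramethyl-1,2,3,3a,4,7,8,8a-octahydroazulen-5-yl]ethyl}-7-hydroxy-2,2,5a,7-tetramethyldecahydro-1-benzoxepin-3-yl acetate (CNP0157376.1)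
Conditions: (S)-2-methyl-CBS-oxazaborolidine (1.0 equiv), catecholborane, toluene/CH2Cl2, −78 °C; MeOH, then aq. work-up
Reagents that add atoms: none
Why: Corey–Bakshi–Shibata reduction, in which the oxazaborolidine binds the enone carbonyl with the α-methylvinyl side as the large group and delivers hydride 1,2 to one face, so the (S)-catalyst should give the (7R)-allylic alcohol by reagent control while catecholborane at −78 °C leaves the acetate and the tertiary alcohols alone.

**Compound list**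

1 | (2E)-1-bromo-3,7-dimethylocta-2,6-diene (geranyl bromide) | CC(C)=CCC/C(C)=C/CBr | starting material
2 | dimethyl (2-oxopropyl)phosphonate | CC(=O)CP(=O)(OC)OC | starting material
3 | dimethyl [(5E)-6,10-dimethyl-2-oxoundeca-5,9-dien-1-yl]phosphonate | COP(=O)(OC)CC(=O)CC/C=C(\C)CCC=C(C)C | intermediate
4 | (benzyloxy)acetaldehyde | O=CCOCc1ccccc1 | starting material
5 | (2E,7E)-1-(benzyloxy)-8,12-dimethyltrideca-2,7,11-trien-4-one | O=C(/C=C/COCc1ccccc1)CC/C=C(\C)CCC=C(C)C | intermediate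
6 | (2E)-1-(benzyloxy)-6-[(2R,3R)-3-{2-[(2R)-3,3-dimethyloxiran-2-yl]ethyl}-3-methyloxiran-2-yl]hex-2-en-4-one | O=C(/C=C/COCc1ccccc1)CC[C@H]1O[C@]1(C)CC[C@H]1OC1(C)C | intermediate
7 | triethyl{[(3Z)-6-(benzyloxy)-1-[(2R,3R)-3-{2-[(2R)-3,3-dimethyloxiran-2-yl]ethyl}-3-methyloxiran-2-yl]hex-3-en-3-yl]oxy}silane | CC[Si](CC)(CC)O/C(=C\CCOCc1ccccc1)CC[C@H]1O[C@]1(C)CC[C@H]1OC1(C)C | intermediate
8 | (3R,5aR,6R,9aR)-6-[2-(benzyloxy)ethyl]-2,2,5a-trimethyl-3-[(triethylsilyl)oxy]octahydro-1-benzoxepin-7(2H)-one | CC[Si](CC)(CC)O[C@@H]1CC[C@]2(C)[C@@H](CCOCc3ccccc3)C(=O)CC[C@H]2OC1(C)C | intermediate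
9 | (3R,5aR,6R,7S,9aR)-6-[2-(benzyloxy)ethyl]-2,2,5a,7-tetramethyl-3-[(triethylsilyl)oxy]decahydro-1-benzoxepin-7-ol | CC[Si](CC)(CC)O[C@@H]1CC[C@]2(C)[C@@H](CCOCc3ccccc3)[C@@](C)(O)CC[C@H]2OC1(C)C | intermediate
10 | {[(3R,5aR,6R,7S,9aR)-6-[2-(benzyloxy)ethyl]-2,2,5a,7-tetramethyl-7-[(trimethylsilyl)oxy]decahydro-1-benzoxepin-3-yl]oxy}triethylsilane | CC[Si](CC)(CC)O[C@@H]1CC[C@]2(C)[C@@H](CCOCc3ccccc3)[C@@](C)(O[Si](C)(C)C)CC[C@H]2OC1(C)C | intermediate
11 | 2-[(3R,5aR,6R,7S,9aR)-2,2,5a,7-tetramethyl-3-[(triethylsilyl)oxy]-7-[(trimethylsilyl)oxy]decahydro-1-benzoxepin-6-yl]ethan-1-ol | CC[Si](CC)(CC)O[C@@H]1CC[C@]2(C)[C@@H](CCO)[C@@](C)(O[Si](C)(C)C)CC[C@H]2OC1(C)C | intermediate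
12 | triethyl{[(3R,5aR,6R,7S,9aR)-6-(2-iodoethyl)-2,2,5a,7-tetramethyl-7-[(trimethylsilyl)oxy]decahydro-1-benzoxepin-3-yl]oxy}silane | CC[Si](CC)(CC)O[C@@H]1CC[C@]2(C)[C@@H](CCI)[C@@](C)(O[Si](C)(C)C)CC[C@H]2OC1(C)C | intermediate
13 | cycloheptane-1,3-dione | O=C1CCCCC(=O)C1 | starting material
14 | 2-methylcycloheptane-1,3-dione | CC1C(=O)CCCCC1=O | intermediate
15 | 2-methyl-3-(2-methylpropoxy)cyclohept-2-en-1-one | CC1=C(OCC(C)C)CCCCC1=O | intermediate
16 | 2-methyl-3-(2-methylpropoxy)-7-(phenylselanyl)cyclohept-2-en-1-one (racemic) | CC1=C(OCC(C)C)CCCC([Se]c2ccccc2)C1=O | intermediate (not isolated)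
17 | 2-methyl-3-(2-methylpropoxy)cyclohepta-2,6-dien-1-one | CC1=C(OCC(C)C)CCC=CC1=O | intermediate
18 | 2-(2-bromoethyl)-2-methyl-1,3-dioxolane | CC1(CCBr)OCCO1 | starting material
19 | [2-(2-methyl-1,3-dioxolan-2-yl)ethyl]magnesium bromide | CC1(CC[Mg]Br)OCCO1 | intermediate (not isolated)
20 | (6S,7S)-2,7-dimethyl-6-[2-(2-methyl-1,3-dioxolan-2-yl)ethyl]-3-(2-methylpropoxy)cyclohept-2-en-1-one | CC1=C(OCC(C)C)CC[C@@H](CCC2(C)OCCO2)[C@H](C)C1=O | intermediate
21 | (6S)-2,7,7-trimethyl-6-[2-(2-methyl-1,3-dioxolan-2-yl)ethyl]-3-(2-methylpropoxy)cyclohept-2-en-1-one | CC1=C(OCC(C)C)CC[C@@H](CCC2(C)OCCO2)C(C)(C)C1=O | intermediate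
22 | trimethyl{[(6R)-2,7,7-trimethyl-6-[2-(2-methyl-1,3-dioxolan-2-yl)ethyl]-3-(2-methylpropoxy)cyclohepta-1,3-dien-1-yl]oxy}silane | CC1=C(O[Si](C)(C)C)C(C)(C)[C@H](CCC2(C)OCCO2)CC=C1OCC(C)C | intermediate (not isolated)
23 | (6R)-2,7,7-trimethyl-6-[2-(2-methyl-1,3-dioxolan-2-yl)ethyl]-3-(2-methylpropoxy)cyclohepta-2,4-dien-1-one | CC1=C(OCC(C)C)C=C[C@@H](CCC2(C)OCCO2)C(C)(C)C1=O | intermediate
24 | {2-[(3R,5aR,6R,7S,9aR)-2,2,5a,7-tetramethyl-3-[(triethylsilyl)oxy]-7-[(trimethylsilyl)oxy]decahydro-1-benzoxepin-6-yl]ethyl}lithium | CC[Si](CC)(CC)O[C@@H]1CC[C@]2(C)[C@@H](CC[Li])[C@@](C)(O[Si](C)(C)C)CC[C@H]2OC1(C)C | intermediate (not isolated)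
25 | dichloro{2-[(3R,5aR,6R,7S,9aR)-2,2,5a,7-tetramethyl-3-[(triethylsilyl)oxy]-7-[(trimethylsilyl)oxy]decahydro-1-benzoxepin-6-yl]ethyl}cerium | CC[Si](CC)(CC)O[C@@H]1CC[C@]2(C)[C@@H](CC[Ce](Cl)Cl)[C@@](C)(O[Si](C)(C)C)CC[C@H]2OC1(C)C | intermediate (not isolated)
26 | (6R)-2,7,7-trimethyl-6-[2-(2-methyl-1,3-dioxolan-2-yl)ethyl]-3-(2-methylpropoxy)-1-{2-[(3R,5aR,6R,7S,9aR)-2,2,5a,7-tetramethyl-3-[(triethylsilyl)oxy]-7-[(trimethylsilyl)oxy]decahydro-1-benzoxepin-6-yl]ethyl}cyclohepta-2,4-dien-1-ol (both C1 epimers) | CC[Si](CC)(CC)O[C@@H]1CC[C@]2(C)[C@@H](CCC3(O)C(C)=C(OCC(C)C)C=C[C@@H](CCC4(C)OCCO4)C3(C)C)[C@@](C)(O[Si](C)(C)C)CC[C@H]2OC1(C)C | intermediate (not isolated)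
27 | (5R)-3-{2-[(3R,5aR,6R,7S,9aR)-3,7-dihydroxy-2,2,5a,7-tetramethyldecahydro-1-benzoxepin-6-yl]ethyl}-2,4,4-trimethyl-5-(3-oxobutyl)cyclohepta-2,6-dien-1-one | O[C@@H]1CC[C@]2(C)[C@@H](CCC3=C(C)C(=O)C=C[C@@H](CCC(C)=O)C3(C)C)[C@@](C)(O)CC[C@H]2OC1(C)C | intermediate
28 | (1R,3aR,8aR)-5-{2-[(3R,5aR,6R,7S,9aR)-3,7-dihydroxy-2,2,5a,7-tetramethyldecahydro-1-benzoxepin-6-yl]ethyl}-1-hydroxy-1,4,4,6-tetramethyl-2,3,3a,4,8,8a-hexahydroazulen-7(1H)-one | O[C@@H]1CC[C@]2(C)[C@@H](CCC3=C(C)C(=O)C[C@@H]4[C@@H](CC[C@@]4(C)O)C3(C)C)[C@@](C)(O)CC[C@H]2OC1(C)C | intermediate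
29 | (3R,5aR,6R,7S,9aR)-7-hydroxy-6-{2-[(1R,3aR,8aR)-1-hydroxy-1,4,4,6-tetramethyl-7-oxo-1,2,3,3a,4,7,8,8a-octahydroazulen-5-yl]ethyl}-2,2,5a,7-tetramethyldecahydro-1-benzoxepin-3-yl acetate | CC(=O)O[C@@H]1CC[C@]2(C)[C@@H](CCC3=C(C)C(=O)C[C@@H]4[C@@H](CC[C@@]4(C)O)C3(C)C)[C@@](C)(O)CC[C@H]2OC1(C)C | intermediate
30 | (3R,5aR,6R,7S,9aR)-6-{2-[(1R,3aR,7R,8aR)-1,7-dihydroxy-1,4,4,6-tetramethyl-1,2,3,3a,4,7,8,8a-octahydroazulen-5-yl]ethyl}-7-hydroxy-2,2,5a,7-tetramethyldecahydro-1-benzoxepin-3-yl acetate | CC(=O)O[C@@H]1CC[C@]2(C)[C@@H](CCC3=C(C)[C@H](O)C[C@@H]4[C@@H](CC[C@@]4(C)O)C3(C)C)[C@@](C)(O)CC[C@H]2OC1(C)C | target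

**Totals and risks**

Total step count: 19. Longest linear sequence: 13 steps (steps 1–9, then 16–19); the right half takes 6 steps before the union.

Steps most likely to fail:

Step 17 (key ring closure). The cross-conjugated dienone may take up the electrons first and be reduced at its C6–C7 double bond, or couple with itself, before the bond to the ketone carbon forms; facial control at the carbinol carbon may also be lower than expected. The fallback closes the ring before the fragments are joined, on an acceptor that is harder to reduce than the ketone. It sets out from 23: the dioxolane is exchanged off with catalytic iodine in acetone to give (6R)-2,7,7-trimethyl-3-(2-methylpropoxy)-6-(3-oxobutyl)cyclohepta-2,4-dien-1-one F1. SmI2/HMPA/t-BuOH then forms the ketyl at the only easily reduced carbonyl and closes the ring 5-exo onto the terminal carbon (C5) of the dienyl vinylogous ester; after protonation and equilibration to the conjugated enol ether this gives (1R,3aR,8aR)-1-hydroxy-1,4,4,6-tetramethyl-7-(2-methylpropoxy)-2,3,3a,4,8,8a-hexahydroazulen-5(1H)-one F2. The tertiary alcohol is silylated with TMSOTf and 2,6-lutidine to (1R,3aR,8aR)-1,4,4,6-tetramethyl-7-(2-methylpropoxy)-1-[(trimethylsilyl)oxy]-2,3,3a,4,8,8a-hexahydroazulen-5(1H)-one F3. Addition of organocerium 25 (made from 12 as in step 16) and treatment with 1 M HCl then comes back to the route at 28.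

Step 5 (cascade). The cation cascade may stop early (elimination or capture of the epoxonium ion before C–C bond formation), or the trisubstituted enol silane may approach the congested tertiary carbon too slowly. The fallback uses a stronger, non-oxygenated π-nucleophile and reveals the ketone afterwards by oxidative cleavage. It sets out from 7: MeLi cleaves the enol silane to the lithium enolate, which is trapped with PhNTf2 as (3Z)-6-(benzyloxy)-1-[(2R,3R)-3-{2-[(2R)-3,3-dimethyloxiran-2-yl]ethyl}-3-methyloxiran-2-yl]hex-3-en-3-yl trifluoromethanesulfonate F4. Pd-catalysed Kumada coupling with (triethylsilyl)methylmagnesium chloride gives {(2Z)-5-(benzyloxy)-2-[2-[(2R,3R)-3-{2-[(2R)-3,3-dimethyloxiran-2-yl]ethyl}-3-methyloxiran-2-yl]ethyl]pent-2-en-1-yl}triethylsilane F5. The same TESOTf-promoted cascade, now terminated by the allylsilane through a β-silyl cation, gives {[(3R,5aR,6S,9aR)-6-[2-(benzyloxy)ethyl]-2,2,5a-trimethyl-7-methylidenedecahydro-1-benzoxepin-3-yl]oxy}triethylsilane F6. Ozonolysis (O3, CH2Cl2, −78 °C; Me2S) and brief DBU treatment come back to the route at 8.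

Step 15 (4,5-dehydrogenation). Deprotonation may occur at the 2-methyl group and not at C4, or palladium may eliminate toward that methyl group, giving an exocyclic isomer. The fallback moves the dehydrogenation to after the union, where the ketone has an ordinary α′-methylene. It sets out from 21 (with 12): organocerium 25 is added to 21 and the adduct is hydrolysed with cold dilute oxalic acid, which should spare the dioxolane and the triethylsilyl ether but remove the tertiary trimethylsilyl group, giving (5S)-3-{2-[(3R,5aR,6R,7S,9aR)-7-hydroxy-2,2,5a,7-tetramethyl-3-[(triethylsilyl)oxy]decahydro-1-benzoxepin-6-yl]ethyl}-2,4,4-trimethyl-5-[2-(2-methyl-1,3-dioxolan-2-yl)ethyl]cyclohept-2-en-1-one F7. LDA (2.2 equiv) and TMSCl, then Pd(OAc)2 (Saegusa–Ito oxidation of the α′-silyl enol ether, the tertiary alcohol being silylated at the same time), give (5R)-2,4,4-trimethyl-5-[2-(2-methyl-1,3-dioxolan-2-yl)ethyl]-3-{2-[(3R,5aR,6R,7S,9aR)-2,2,5a,7-tetramethyl-3-[(triethylsilyl)oxy]-7-[(trimethylsilyl)oxy]decahydro-1-benzoxepin-6-yl]ethyl}cyclohepta-2,6-dien-1-one F8. Treatment with 1 M HCl in THF comes back to the route at 27.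

**Further compounds**

F1 | step 17 | (6R)-2,7,7-trimethyl-3-(2-methylpropoxy)-6-(3-oxobutyl)cyclohepta-2,4-dien-1-one | CC1=C(OCC(C)C)C=C[C@@H](CCC(C)=O)C(C)(C)C1=O
F2 | step 17 | (1R,3aR,8aR)-1-hydroxy-1,4,4,6-tetramethyl-7-(2-methylpropoxy)-2,3,3a,4,8,8a-hexahydroazulen-5(1H)-one | CC1=C(OCC(C)C)C[C@@H]2[C@@H](CC[C@@]2(C)O)C(C)(C)C1=O
F3 | step 17 | (1R,3aR,8aR)-1,4,4,6-tetramethyl-7-(2-methylpropoxy)-1-[(trimethylsilyl)oxy]-2,3,3a,4,8,8a-hexahydroazulen-5(1H)-one | CC1=C(OCC(C)C)C[C@@H]2[C@@H](CC[C@@]2(C)O[Si](C)(C)C)C(C)(C)C1=O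
F4 | step 5 | (3Z)-6-(benzyloxy)-1-[(2R,3R)-3-{2-[(2R)-3,3-dimethyloxiran-2-yl]ethyl}-3-methyloxiran-2-yl]hex-3-en-3-yl trifluoromethanesulfonate | O=S(=O)(O/C(=C\CCOCc1ccccc1)CC[C@H]1O[C@]1(C)CC[C@H]1OC1(C)C)C(F)(F)F
F5 | step 5 | {(2Z)-5-(benzyloxy)-2-[2-[(2R,3R)-3-{2-[(2R)-3,3-dimethyloxiran-2-yl]ethyl}-3-methyloxiran-2-yl]ethyl]pent-2-en-1-yl}triethylsilane | CC[Si](CC)(CC)C/C(=C\CCOCc1ccccc1)CC[C@H]1O[C@]1(C)CC[C@H]1OC1(C)C
F6 | step 5 | {[(3R,5aR,6S,9aR)-6-[2-(benzyloxy)ethyl]-2,2,5a-trimethyl-7-methylidenedecahydro-1-benzoxepin-3-yl]oxy}triethylsilane | CC[Si](CC)(CC)O[C@@H]1CC[C@]2(C)[C@@H](CCOCc3ccccc3)C(=C)CC[C@H]2OC1(C)C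
F7 | step 15 | (5S)-3-{2-[(3R,5aR,6R,7S,9aR)-7-hydroxy-2,2,5a,7-tetramethyl-3-[(triethylsilyl)oxy]decahydro-1-benzoxepin-6-yl]ethyl}-2,4,4-trimethyl-5-[2-(2-methyl-1,3-dioxolan-2-yl)ethyl]cyclohept-2-en-1-one | CC[Si](CC)(CC)O[C@@H]1CC[C@]2(C)[C@@H](CCC3=C(C)C(=O)CC[C@@H](CCC4(C)OCCO4)C3(C)C)[C@@](C)(O)CC[C@H]2OC1(C)C
F8 | step 15 | (5R)-2,4,4-trimethyl-5-[2-(2-methyl-1,3-dioxolan-2-yl)ethyl]-3-{2-[(3R,5aR,6R,7S,9aR)-2,2,5a,7-tetramethyl-3-[(triethylsilyl)oxy]-7-[(trimethylsilyl)oxy]decahydro-1-benzoxepin-6-yl]ethyl}cyclohepta-2,6-dien-1-one | CC[Si](CC)(CC)O[C@@H]1CC[C@]2(C)[C@@H](CCC3=C(C)C(=O)C=C[C@@H](CCC4(C)OCCO4)C3(C)C)[C@@](C)(O[Si](C)(C)C)CC[C@H]2OC1(C)C
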